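**Plan**
The retrosynthesis cuts first the C15–O acyl bond of the 3-phenylpropanoate, then the C12–C13 bond, and traces the C12 bromide and C8 silyl ether back to the lactone of (+)-sclareolide (labdane numbering).
Enabling feature: C13 is a methyl-bearing methine β to the oxygenated C15, so with C15 at the ester level C13–C14–C15 is a crotonate acceptor; C12 is a primary carbon two atoms from C9 of ring B and can be a Grignard carbon.
Forward: sclareolide is reduced to the C8,C12-diol, the C8 alcohol is masked as a triethylsilyl ether, and C12 becomes bromide and then alkylmagnesium. This adds 1,4 to methyl (E)-crotonate under copper/chiral diphosphine catalysis; C15 is then reduced, the silyl group removed and the primary alcohol acylated.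
Stereochemistry: C5, C8, C9 and C10 of the trans-decalin (rings A and B) come unchanged from sclareolide; C13 (S) is set by the catalyst in the fragment union.

Key step: step 5

Assumption: the Josiphos antipode named in step 5 is taken to be the one that delivers the alkyl group to the Re face of C3 of methyl (E)-but-2-enoate, which is the face that leads to 13S. Both antipodes are commercial, and the sense would be confirmed on a model primary Grignard reagent before bromide 5 is committed.

Step 1
Reactants: 1 (+)-sclareolide, (3aR,5aS,9aS,9bR)-3a,6,6,9a-tetramethyldecahydronaphtho[2,1-b]furan-2(1H)-one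
Product: 2 (1R,2R,4aS,8aS)-1-(2-hydroxyethyl)-2,5,5,8a-tetramethyldecahydronaphthalen-2-ol
Conditions: LiAlH4, THF, 0 °C to rt; H2O quench
Reagents that add atoms: none
Why: LiAlH4 reduction of a γ-lactone to the 1,4-diol breaks only the acyl C12–O bond, so C8 and C9 keep the configuration of sclareolide and no new stereocentre arises.

Step 2
Reactants: 2 (1R,2R,4aS,8aS)-1-(2-hydroxyethyl)-2,5,5,8a-tetramethyldecahydronaphthalen-2-ol
Product: 3 triethyl{2-[(1R,2R,4aS,8aS)-2,5,5,8a-tetramethyl-2-(triethylsilyloxy)decahydronaphthalen-1-yl]ethoxy}silane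
Conditions: TESOTf (2.5 equiv), 2,6-lutidine, CH2Cl2, −78 to 0 °C
Reagents that add atoms: triethylsilyl trifluoromethanesulfonate, CC[Si](CC)(CC)OS(=O)(=O)C(F)(F)F
Why: Silyl triflate with a hindered pyridine base (standard silylation of hindered alcohols) silylates the primary C12 hydroxyl and the equatorial tertiary C8 hydroxyl at oxygen without breaking the C8–O bond, so no stereocentre is affected.

Step 3
Reactants: 3 triethyl{2-[(1R,2R,4aS,8aS)-2,5,5,8a-tetramethyl-2-(triethylsilyloxy)decahydronaphthalen-1-yl]ethoxy}silane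
Product: 4 2-[(1R,2R,4aS,8aS)-2,5,5,8a-tetramethyl-2-(triethylsilyloxy)decahydronaphthalen-1-yl]ethan-1-ol
Conditions: PPTS (0.1 equiv), MeOH/CH2Cl2 1:1, 0 °C
Reagents that add atoms: none
Why: Acid-catalysed methanolysis of silyl ethers is governed by steric access to silicon, so the primary C12 triethylsilyl ether should be cleaved much faster than the tertiary C8 ether flanked by the axial C8 methyl group (selective desilylation).

Step 4
Reactants: 4 2-[(1R,2R,4aS,8aS)-2,5,5,8a-tetramethyl-2-(triethylsilyloxy)decahydronaphthalen-1-yl]ethan-1-ol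
Product: 5 {[(1R,2R,4aS,8aS)-1-(2-bromoethyl)-2,5,5,8a-tetramethyldecahydronaphthalen-2-yl]oxy}triethylsilane
Conditions: CBr4, PPh3, imidazole, CH2Cl2, 0 °C
Reagents that add atoms: carbon tetrabromide, BrC(Br)(Br)Br
Why: Appel bromination converts the primary alcohol through its alkoxyphosphonium ion by SN2 attack of bromide at C12, and the cold imidazole-buffered medium should keep the hindered C8 silyloxy oxygen from closing the tetrahydrofuran ring.

Step 5
Reactants: 5 {[(1R,2R,4aS,8aS)-1-(2-bromoethyl)-2,5,5,8a-tetramethyldecahydronaphthalen-2-yl]oxy}triethylsilane; 6 methyl (E)-but-2-enoate (methyl crotonate)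
Product: 9 methyl (3S)-3-methyl-5-[(1R,2R,4aS,8aS)-2,5,5,8a-tetramethyl-2-(triethylsilyloxy)decahydronaphthalen-1-yl]pentanoate, via alkylmagnesium bromide 7 (not isolated), via bromomagnesium enolate 8 (not isolated)
Conditions: Mg turnings, Et2O, reflux; then slow addition (2 h) to 6 (1.5 equiv), CuBr·SMe2 (5 mol %), (R)-1-[(S)-2-(diphenylphosphino)ferrocenyl]ethyldicyclohexylphosphine (Josiphos, C36H44FeP2, 6 mol %), tBuOMe, −75 °C; sat. aq NH4Cl
Reagents that add atoms: none
Why: Transmetallation of 7 to the monovalent copper bromide–diphosphine complex gives an alkylcopper species that binds the C=C of 6 as a π-complex, adds oxidatively at C3 (the future C13) to a σ-bonded trivalent copper enolate and reductively eliminates to forge C12–C13, leaving enolate 8, which is protonated on quench. The closest known reaction type is the copper/ferrocenyl-diphosphine-catalysed enantioselective conjugate addition of primary alkyl Grignard reagents to acyclic (E)-α,β-unsaturated methyl esters. No ring is closed. The only new stereocentre, C13, is set by the chiral ligand, which must direct the alkyl group to the Re face of C3 of the (E)-enoate to give 13S, while the ring stereocentres lie four or more bonds from the reacting carbon and should not override the catalyst. The step needs 1,4- over 1,2-chemoselectivity and catalyst-controlled facial selectivity, which should be secured by slow addition at −75 °C in tBuOMe with bromide as counter-ion (keeping the uncatalysed background negligible), by the pure E geometry of 6 and by the primary, α-unbranched nature of the C12 carbanion. The C8 oxygen is carried as the triethylsilyl ether so that no acidic proton or chelating alkoxide interferes with magnesium insertion or with the copper catalyst.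

Step 6
Reactants: 9 methyl (3S)-3-methyl-5-[(1R,2R,4aS,8aS)-2,5,5,8a-tetramethyl-2-(triethylsilyloxy)decahydronaphthalen-1-yl]pentanoate
Product: 10 (3S)-3-methyl-5-[(1R,2R,4aS,8aS)-2,5,5,8a-tetramethyl-2-(triethylsilyloxy)decahydronaphthalen-1-yl]pentan-1-ol
Conditions: LiAlH4, THF, 0 °C; H2O quench
Reagents that add atoms: none
Why: LiAlH4 reduces the methyl ester to the C15 primary alcohol while the silyl ether is inert and C13, which is β to the carbonyl group, cannot epimerise (ester reduction).

Step 7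
Reactants: 10 (3S)-3-methyl-5-[(1R,2R,4aS,8aS)-2,5,5,8a-tetramethyl-2-(triethylsilyloxy)decahydronaphthalen-1-yl]pentan-1-ol
Product: 11 (1R,2R,4aS,8aS)-1-[(3S)-5-hydroxy-3-methylpentyl]-2,5,5,8a-tetramethyldecahydronaphthalen-2-ol
Conditions: TBAF (1 M in THF), THF, rt to 50 °C
Reagents that add atoms: none
Why: Fluoride attacks silicon and cleaves the Si–O bond of the tertiary triethylsilyl ether (fluoride desilylation) at a stage where no ester is present, leaving the C8–O bond and its configuration untouched.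

Step 8
Reactants: 11 (1R,2R,4aS,8aS)-1-[(3S)-5-hydroxy-3-methylpentyl]-2,5,5,8a-tetramethyldecahydronaphthalen-2-ol; 12 3-phenylpropanoyl chloride
Product: 13 (3S)-5-[(1R,2R,4aS,8aS)-2-hydroxy-2,5,5,8a-tetramethyldecahydronaphthalen-1-yl]-3-methylpentyl 3-phenylpropanoate (target)
Conditions: 12 (1.05 equiv), pyridine, CH2Cl2, 0 °C
Reagents that add atoms: none
Why: Acylation with an acid chloride and pyridine is selective for the unhindered primary C15 hydroxyl because the tertiary C8 hydroxyl flanked by the axial methyl group is acylated only under forcing conditions (chemoselective esterification).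

**Compound list**
1 | (+)-sclareolide, (3aR,5aS,9aS,9bR)-3a,6,6,9a-tetramethyldecahydronaphtho[2,1-b]furan-2(1H)-one | O=C1C[C@@H]2[C@@]3(C)CCCC(C)(C)[C@@H]3CC[C@@]2(C)O1 | starting material
2 | (1R,2R,4aS,8aS)-1-(2-hydroxyethyl)-2,5,5,8a-tetramethyldecahydronaphthalen-2-ol | OCC[C@@H]1[C@@]2(C)CCCC(C)(C)[C@@H]2CC[C@@]1(C)O | intermediate
3 | triethyl{2-[(1R,2R,4aS,8aS)-2,5,5,8a-tetramethyl-2-(triethylsilyloxy)decahydronaphthalen-1-yl]ethoxy}silane | CC[Si](CC)(CC)OCC[C@@H]1[C@@]2(C)CCCC(C)(C)[C@@H]2CC[C@@]1(C)O[Si](CC)(CC)CC | intermediate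
4 | 2-[(1R,2R,4aS,8aS)-2,5,5,8a-tetramethyl-2-(triethylsilyloxy)decahydronaphthalen-1-yl]ethan-1-ol | OCC[C@@H]1[C@@]2(C)CCCC(C)(C)[C@@H]2CC[C@@]1(C)O[Si](CC)(CC)CC | intermediate
5 | {[(1R,2R,4aS,8aS)-1-(2-bromoethyl)-2,5,5,8a-tetramethyldecahydronaphthalen-2-yl]oxy}triethylsilane | BrCC[C@@H]1[C@@]2(C)CCCC(C)(C)[C@@H]2CC[C@@]1(C)O[Si](CC)(CC)CC | intermediate
6 | methyl (E)-but-2-enoate | C/C=C/C(=O)OC | starting material
7 | bromo{2-[(1R,2R,4aS,8aS)-2,5,5,8a-tetramethyl-2-(triethylsilyloxy)decahydronaphthalen-1-yl]ethyl}magnesium (Grignard reagent, not isolated) | Br[Mg]CC[C@@H]1[C@@]2(C)CCCC(C)(C)[C@@H]2CC[C@@]1(C)O[Si](CC)(CC)CC | intermediate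
8 | bromomagnesium enolate of 9, O-bromomagnesio O-methyl ketene acetal with C13 already S-configured (not isolated) | C[C@H](C=C(OC)O[Mg]Br)CC[C@@H]1[C@@]2(C)CCCC(C)(C)[C@@H]2CC[C@@]1(C)O[Si](CC)(CC)CC | intermediate
9 | methyl (3S)-3-methyl-5-[(1R,2R,4aS,8aS)-2,5,5,8a-tetramethyl-2-(triethylsilyloxy)decahydronaphthalen-1-yl]pentanoate | C[C@H](CC(=O)OC)CC[C@@H]1[C@@]2(C)CCCC(C)(C)[C@@H]2CC[C@@]1(C)O[Si](CC)(CC)CC | intermediate
10 | (3S)-3-methyl-5-[(1R,2R,4aS,8aS)-2,5,5,8a-tetramethyl-2-(triethylsilyloxy)decahydronaphthalen-1-yl]pentan-1-ol | C[C@H](CCO)CC[C@@H]1[C@@]2(C)CCCC(C)(C)[C@@H]2CC[C@@]1(C)O[Si](CC)(CC)CC | intermediate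
11 | (1R,2R,4aS,8aS)-1-[(3S)-5-hydroxy-3-methylpentyl]-2,5,5,8a-tetramethyldecahydronaphthalen-2-ol | C[C@H](CCO)CC[C@@H]1[C@@]2(C)CCCC(C)(C)[C@@H]2CC[C@@]1(C)O | intermediate
12 | 3-phenylpropanoyl chloride | O=C(Cl)CCc1ccccc1 | starting material
13 | (3S)-5-[(1R,2R,4aS,8aS)-2-hydroxy-2,5,5,8a-tetramethyldecahydronaphthalen-1-yl]-3-methylpentyl 3-phenylpropanoate | C[C@H](CCOC(=O)CCc1ccccc1)CC[C@@H]1[C@@]2(C)CCCC(C)(C)[C@@H]2CC[C@@]1(C)O | target

**Summary**
Total step count: 8. Longest linear sequence: 8 steps (1 to 13).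

**Steps most likely to fail**

Step 5. The bulky, silyloxy-bearing Grignard reagent may add 1,2 to the ester, or the catalyst may give insufficient facial control at C13. The fallback sets out from 5 (through 7) and comes back at 9. Reagent 7 is converted with CuBr·SMe2 (1 equiv, THF, −40 °C) into the alkylcopper reagent, which adds syn across methyl but-2-ynoate at −78 °C and is protonated cold to give methyl (2E)-3-methyl-5-[(1R,2R,4aS,8aS)-2,5,5,8a-tetramethyl-2-(triethylsilyloxy)decahydronaphthalen-1-yl]pent-2-enoate F1. C13 is then set separately by ligand-controlled conjugate reduction of F1 with copper hydride [Cu(OAc)2, the p-Tol-BINAP antipode that delivers hydride to the face giving 13S, polymethylhydrosiloxane, t-BuOH, toluene], which should give 9.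

Step 4. The C8 silyloxy oxygen may take part at the activated C12 carbon, closing the tetrahydrofuran ring with loss of the silyl group. The fallback sets out from 4 and comes back at 10, and never places a leaving group on C12.
- Dess–Martin oxidation of 4 gives 2-[(1R,2R,4aS,8aS)-2,5,5,8a-tetramethyl-2-(triethylsilyloxy)decahydronaphthalen-1-yl]acetaldehyde F2.
- Anti-crotylation of F2 with (E)-crotyldiisopinocampheylborane (pinene antipode chosen for the C13 configuration drawn; THF, −78 °C; NaOH, H2O2) forms C12–C13 and sets C13 under reagent control. It should give (2S,3R)-3-methyl-1-[(1R,2R,4aS,8aS)-2,5,5,8a-tetramethyl-2-(triethylsilyloxy)decahydronaphthalen-1-yl]pent-4-en-2-ol F3.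
- The superfluous C12 hydroxyl is converted with 1,1'-thiocarbonyldiimidazole and DMAP into O-{(2S,3R)-3-methyl-1-[(1R,2R,4aS,8aS)-2,5,5,8a-tetramethyl-2-(triethylsilyloxy)decahydronaphthalen-1-yl]pent-4-en-2-yl} 1H-imidazole-1-carbothioate F4.
- Radical deoxygenation of F4 (Bu3SnH, AIBN, toluene, 80 °C) gives triethyl{[(1R,2R,4aS,8aS)-2,5,5,8a-tetramethyl-1-[(3S)-3-methylpent-4-en-1-yl]decahydronaphthalen-2-yl]oxy}silane F5.
- Hydroboration–oxidation of F5 (9-BBN, THF; NaOH, H2O2) then gives 10.

Step 3. Selectivity between the two silyl ethers may erode, with loss of the C8 silyl group as well or its migration to the primary oxygen. The fallback sets out from 2 and comes back at 4, using two orthogonal protecting groups instead of a kinetic differentiation. Selective acetylation of the primary hydroxyl (Ac2O, pyridine, 0 °C) gives 2-[(1R,2R,4aS,8aS)-2-hydroxy-2,5,5,8a-tetramethyldecahydronaphthalen-1-yl]ethyl acetate F6. Silylation of the tertiary hydroxyl (TESOTf, 2,6-lutidine) gives 2-[(1R,2R,4aS,8aS)-2,5,5,8a-tetramethyl-2-(triethylsilyloxy)decahydronaphthalen-1-yl]ethyl acetate F7. Methanolysis of the acetate (K2CO3, MeOH) then gives 4.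

Further compounds
F1 | step 5 | methyl (2E)-3-methyl-5-[(1R,2R,4aS,8aS)-2,5,5,8a-tetramethyl-2-(triethylsilyloxy)decahydronaphthalen-1-yl]pent-2-enoate | C/C(=C\C(=O)OC)CC[C@@H]1[C@@]2(C)CCCC(C)(C)[C@@H]2CC[C@@]1(C)O[Si](CC)(CC)CC
F2 | step 4 | 2-[(1R,2R,4aS,8aS)-2,5,5,8a-tetramethyl-2-(triethylsilyloxy)decahydronaphthalen-1-yl]acetaldehyde | O=CC[C@@H]1[C@@]2(C)CCCC(C)(C)[C@@H]2CC[C@@]1(C)O[Si](CC)(CC)CC
F3 | step 4 | (2S,3R)-3-methyl-1-[(1R,2R,4aS,8aS)-2,5,5,8a-tetramethyl-2-(triethylsilyloxy)decahydronaphthalen-1-yl]pent-4-en-2-ol | C[C@H](C=C)[C@@H](O)C[C@@H]1[C@@]2(C)CCCC(C)(C)[C@@H]2CC[C@@]1(C)O[Si](CC)(CC)CC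
F4 | step 4 | O-{(2S,3R)-3-methyl-1-[(1R,2R,4aS,8aS)-2,5,5,8a-tetramethyl-2-(triethylsilyloxy)decahydronaphthalen-1-yl]pent-4-en-2-yl} 1H-imidazole-1-carbothioate | C[C@H](C=C)[C@@H](OC(=S)n1ccnc1)C[C@@H]1[C@@]2(C)CCCC(C)(C)[C@@H]2CC[C@@]1(C)O[Si](CC)(CC)CC
F5 | step 4 | triethyl{[(1R,2R,4aS,8aS)-2,5,5,8a-tetramethyl-1-[(3S)-3-methylpent-4-en-1-yl]decahydronaphthalen-2-yl]oxy}silane | C[C@H](C=C)CC[C@@H]1[C@@]2(C)CCCC(C)(C)[C@@H]2CC[C@@]1(C)O[Si](CC)(CC)CC
F6 | step 3 | 2-[(1R,2R,4aS,8aS)-2-hydroxy-2,5,5,8a-tetramethyldecahydronaphthalen-1-yl]ethyl acetate | CC(=O)OCC[C@@H]1[C@@]2(C)CCCC(C)(C)[C@@H]2CC[C@@]1(C)O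
F7 | step 3 | 2-[(1R,2R,4aS,8aS)-2,5,5,8a-tetramethyl-2-(triethylsilyloxy)decahydronaphthalen-1-yl]ethyl acetate | CC(=O)OCC[C@@H]1[C@@]2(C)CCCC(C)(C)[C@@H]2CC[C@@]1(C)O[Si](CC)(CC)CC
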